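**Plan** (locants follow the naphthalen-2(3H)-one skeleton: C2 = ketone, C1=C8a and C7=C8 = alkenes, C3 = carbinol, C4a/C5 = methyl-bearing carbons, C6 = ester carbon)

- Retrosynthesis: the C3–OH bond (enolate oxidation) and the C6–O ester bond are cut last; then C1–C2 and C4a–C8a of the enone ring A are cut together.
- Enabling feature: in ring A the four carbons C2(=O)–C3–C4–C4a(quaternary, Me) are a latent cyclobutanone and C1=C8a is a latent alkyne. The alkyne hangs on C4a through C5, C6 and the cis C7=C8 alkene of ring B, so rhodium insertion into the acyl–C4a bond and alkyne uptake make rings A and B at once.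
- Forward, chain first: (S)-but-3-yn-2-ol and a silyl diynal are joined by an anti propargylation (sets C5 and C6). The new terminal alkyne becomes a 1-alkenylcyclopropanol, which is ring-expanded to the 2,2-disubstituted cyclobutanone (sets C4a). Cis semi-reduction then gives the Z-enyne.
- Rings: cyclopropane (bought) → cyclobutanone → rings A and B in one operation. Then desilylation, esterification with the (6R)-hydroxydienoic acid, and C3 hydroxylation.
- Stereochemistry: C5/C6 by chirality transfer from the butynol; C4a by 1,2-induction in the ring expansion; C3 by the angular C4a methyl; the side-chain carbinol from (R)-2-hydroxy-2-methylbutanoic acid.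

Key step: step 10

Remark: 1-ethoxycyclopropan-1-ol and (R)-2-hydroxy-2-methylbutanoic acid are taken as purchasable; the former can otherwise be freed from its commercial trimethylsilyl ether with methanol.

**Step 1**
Reactants: 1 1,4-bis(trimethylsilyl)buta-1,3-diyne
Product: 3 5-(trimethylsilyl)penta-2,4-diynal, via lithium diynide 2 (not isolated)
Conditions: MeLi·LiBr (1.0 equiv), THF, 25 °C; DMF, −78 → 0 °C; inverse quench into aq. KH2PO4, 0 °C
Reagents that add atoms: N,N-dimethylformamide, CN(C)C=O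
Why: Mono-desilylation of the symmetric diyne gives the lithium diynide, and its formylation with DMF followed by a buffered reverse quench (acetylide formylation) should give the ynal without amine conjugate addition.

**Step 2**
Reactants: 4 (S)-but-3-yn-2-ol
Product: 5 (S)-but-3-yn-2-yl methanesulfonate
Conditions: MsCl, Et3N, CH2Cl2, −78 → 0 °C
Reagents that add atoms: methanesulfonyl chloride, CS(Cl)(=O)=O
Why: O-sulfonylation does not touch the stereocentre, so the propargylic mesylate keeps the S configuration.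

**Step 3**
Reactants: 3 5-(trimethylsilyl)penta-2,4-diynal; 5 (S)-but-3-yn-2-yl methanesulfonate
Product: 7 (3R,4R)-3-methyl-8-(trimethylsilyl)octa-1,5,7-triyn-4-ol, via allenylzinc methanesulfonate 6 (not isolated)
Conditions: Pd(OAc)2 (5 mol%), PPh3 (5 mol%), Et2Zn (3 equiv), THF, −78 → −20 °C
Reagents that add atoms: none
Why: In this Marshall propargylation zerovalent palladium displaces the mesylate in the anti SN2′ sense, transmetalation gives a configurationally defined allenylzinc, and its cyclic SE2′ addition to the ynal should give the anti adduct, with the methyl-bearing carbon formed with net inversion (3R) and the carbinol as 4R.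

**Step 4**
Reactants: 7 (3R,4R)-3-methyl-8-(trimethylsilyl)octa-1,5,7-triyn-4-ol
Product: 8 tert-butyl(dimethyl){[(3R,4R)-3-methyl-8-(trimethylsilyl)octa-1,5,7-triyn-4-yl]oxy}silane
Conditions: TBSCl, imidazole, DMF, 25 °C
Reagents that add atoms: tert-butyldimethylsilyl chloride, CC(C)(C)[Si](C)(C)Cl
Why: Silylation of the secondary propargylic alcohol protects it against the boron and lithium reagents that follow and leaves both stereocentres untouched.

**Step 5**
Reactants: 8 tert-butyl(dimethyl){[(3R,4R)-3-methyl-8-(trimethylsilyl)octa-1,5,7-triyn-4-yl]oxy}silane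
Product: 10 {[(3S,4R)-2-bromo-3-methyl-8-(trimethylsilyl)oct-1-en-5,7-diyn-4-yl]oxy}(tert-butyl)dimethylsilane, via (Z)-2-bromoalk-1-enyl-9-BBN adduct 9 (not isolated)
Conditions: B-bromo-9-borabicyclo[3.3.1]nonane (1.1 equiv), CH2Cl2, 0 °C; then AcOH, 0 → 25 °C
Reagents that add atoms: B-bromo-9-borabicyclo[3.3.1]nonane, BrB1C2CCCC1CCC2
Why: Markovnikov syn bromoboration occurs at the only terminal alkyne (the internal and silyl-capped triple bonds react far more slowly), and protonolysis of the alkenyl C–B bond should give the 2-bromo-1-alkene; the change of descriptor to 3S is only a change of CIP priorities.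

**Step 6**
Reactants: 10 {[(3S,4R)-2-bromo-3-methyl-8-(trimethylsilyl)oct-1-en-5,7-diyn-4-yl]oxy}(tert-butyl)dimethylsilane; 11 1-ethoxycyclopropan-1-ol
Product: 14 1-[(3R,4R)-4-{[tert-butyl(dimethyl)silyl]oxy}-3-methyl-8-(trimethylsilyl)oct-1-en-5,7-diyn-2-yl]cyclopropan-1-ol, via alkenyllithium 12 (not isolated), via bromomagnesium 1-ethoxycyclopropan-1-olate 13 (not isolated)
Conditions: 10, t-BuLi (2.0 equiv), Et2O, −78 °C; separately 11, MeMgBr (1.0 equiv), THF, 0 °C; combine, −78 → 25 °C; aq. NH4Cl
Reagents that add atoms: none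
Why: Bromine–lithium exchange gives the 1,1-disubstituted alkenyllithium, which should add to the cyclopropanone released in the flask from the magnesium hemiacetalate (1,2-addition to a cyclopropanone equivalent) without touching either stereocentre.

**Step 7**
Reactants: 14 1-[(3R,4R)-4-{[tert-butyl(dimethyl)silyl]oxy}-3-methyl-8-(trimethylsilyl)oct-1-en-5,7-diyn-2-yl]cyclopropan-1-ol
Product: 15 (2R)-2-[(2R,3R)-3-{[tert-butyl(dimethyl)silyl]oxy}-7-(trimethylsilyl)hepta-4,6-diyn-2-yl]-2-methylcyclobutan-1-one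
Conditions: TsOH·H2O (10 mol%), CH2Cl2, −20 → 0 °C
Reagents that add atoms: none
Why: Protonation of the 1,1-disubstituted alkene gives a tertiary cyclopropylcarbinyl cation (the new methyl group), and a cyclopropane C–C bond migrates to it (protio-semipinacol ring expansion of a 1-alkenylcyclopropanol) on the face anti to the bulky silyloxy-diynyl branch of the neighbouring methyl-bearing stereocentre (Felkin–Anh-type arrangement, hydrogen inside), which should set the quaternary carbon as 2R.

**Step 8**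
Reactants: 15 (2R)-2-[(2R,3R)-3-{[tert-butyl(dimethyl)silyl]oxy}-7-(trimethylsilyl)hepta-4,6-diyn-2-yl]-2-methylcyclobutan-1-one
Product: 16 (2R)-2-[(2R,3S,4Z)-3-{[tert-butyl(dimethyl)silyl]oxy}-7-(trimethylsilyl)hept-4-en-6-yn-2-yl]-2-methylcyclobutan-1-one
Conditions: Zn dust activated with Cu(OAc)2 and AgNO3, MeOH/H2O (1:1), 25–40 °C
Reagents that add atoms: none
Why: In this Boland reduction activated zinc delivers two hydrogens syn to the conjugated, non-silylated triple bond only (the silyl-capped alkyne and the ketone are inert), so the 4Z enyne should result; the 3S descriptor is a priority change, not an inversion.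

**Step 9**
Reactants: 16 (2R)-2-[(2R,3S,4Z)-3-{[tert-butyl(dimethyl)silyl]oxy}-7-(trimethylsilyl)hept-4-en-6-yn-2-yl]-2-methylcyclobutan-1-one
Product: 17 (2R)-2-[(2R,3S,4Z)-3-{[tert-butyl(dimethyl)silyl]oxy}hept-4-en-6-yn-2-yl]-2-methylcyclobutan-1-one
Conditions: K2CO3, MeOH, 0 °C
Reagents that add atoms: none
Why: Methanolysis cleaves the alkynyl C–Si bond selectively, while the silyl ether and the non-epimerisable alpha-quaternary cyclobutanone should survive the mild base.

**Step 10**
Reactants: 17 (2R)-2-[(2R,3S,4Z)-3-{[tert-butyl(dimethyl)silyl]oxy}hept-4-en-6-yn-2-yl]-2-methylcyclobutan-1-one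
Product: 18 (4aR,5R,6S)-6-{[tert-butyl(dimethyl)silyl]oxy}-4a,5-dimethyl-4,4a,5,6-tetrahydronaphthalen-2(3H)-one
Conditions: [Rh(CO)2Cl]2 (5 mol%), PMe2Ph (20 mol%), 1,4-dioxane (0.02 M), 130 °C, sealed tube
Reagents that add atoms: none
Why: Monovalent rhodium inserts oxidatively into the cyclobutanone bond between the carbonyl carbon and the quaternary alpha-carbon (directly, or after reversible insertion at the less hindered side and CO extrusion/re-insertion), the resulting five-membered acyl-rhodacycle of trivalent rhodium takes up the tethered alkyne by syn migratory insertion, and C(acyl)–C(sp2) reductive elimination releases the dienone and the catalyst. The closest known reaction type is the rhodium-catalysed intramolecular "cut-and-sew" (formal [4+2]) of 2,2-disubstituted cyclobutanones with alkynes tethered at C2, which gives cyclohexenone-fused bicycles with an angular quaternary carbon. Ring B closes in the insertion event as a six-membered ring in the exo-dig sense (new C4a–C8a bond, the alkyne carbon next to the tether bonding to the quaternary carbon), and ring A arises by two-carbon expansion of the four-membered ring when the C1–C2 bond forms in the reductive elimination. No new stereocentre is created: C4a is carried over with retention because its C–C bond is exchanged for C–Rh and then C–C on the same face, and C5 and C6 in the tether are not involved. The step needs site selectivity for the hindered proximal C–C bond over the distal one and chemoselectivity against decarbonylation and alkyne oligomerisation; the cis alkene of the tether holds the alkyne within reach of the proximal bond only, the small electron-rich phosphine favours insertion at the congested bond, and high dilution protects the terminal alkyne.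

**Step 11**
Reactants: 18 (4aR,5R,6S)-6-{[tert-butyl(dimethyl)silyl]oxy}-4a,5-dimethyl-4,4a,5,6-tetrahydronaphthalen-2(3H)-one
Product: 19 (4aR,5R,6S)-6-hydroxy-4a,5-dimethyl-4,4a,5,6-tetrahydronaphthalen-2(3H)-one
Conditions: HF·pyridine, pyridine, THF, 0 → 25 °C
Reagents that add atoms: none
Why: Buffered fluoride cleaves the silyl ether without base-mediated damage to the cross-conjugated dienone, and no stereocentre is affected.

**Step 12**
Reactants: 20 (R)-2-hydroxy-2-methylbutanoic acid
Product: 21 methyl (R)-2-hydroxy-2-methylbutanoate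
Conditions: MeOH, H2SO4 (cat.), reflux
Reagents that add atoms: methanol, CO
Why: Fischer esterification of the chiral-pool acid leaves the non-epimerisable tertiary carbinol stereocentre unchanged.

**Step 13**
Reactants: 21 methyl (R)-2-hydroxy-2-methylbutanoate
Product: 22 methyl (R)-2-methyl-2-[(triethylsilyl)oxy]butanoate
Conditions: TESOTf, 2,6-lutidine, CH2Cl2, 0 °C
Reagents that add atoms: triethylsilyl trifluoromethanesulfonate, CC[Si](CC)(CC)OS(=O)(=O)C(F)(F)F
Why: The silyl triflate silylates the hindered tertiary alcohol, which stabilises the alpha-oxygenated aldehyde of the next step.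

**Step 14**
Reactants: 22 methyl (R)-2-methyl-2-[(triethylsilyl)oxy]butanoate
Product: 23 (R)-2-methyl-2-[(triethylsilyl)oxy]butanal
Conditions: i-Bu2AlH (1.1 equiv), CH2Cl2, −78 °C; Rochelle salt work-up
Reagents that add atoms: none
Why: The alpha-silyloxy group stabilises the tetrahedral aluminium hemiacetal at low temperature, so partial reduction should stop at the aldehyde.

**Step 15**
Reactants: 23 (R)-2-methyl-2-[(triethylsilyl)oxy]butanal; 24 ethyl (2E)-4-(diethoxyphosphoryl)but-2-enoate
Product: 26 ethyl (2E,4E,6R)-6-methyl-6-[(triethylsilyl)oxy]octa-2,4-dienoate, via lithiated phosphonate 25 (not isolated)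
Conditions: 24, LiN(SiMe3)2, THF, −78 °C; then 23, −78 → 0 °C
Reagents that add atoms: none
Why: The vinylogous Horner–Wadsworth–Emmons reaction of the stabilised phosphonate anion should give the new C4=C5 alkene E under thermodynamic control while the C2=C3 alkene keeps its E geometry.

**Step 16**
Reactants: 26 ethyl (2E,4E,6R)-6-methyl-6-[(triethylsilyl)oxy]octa-2,4-dienoate
Product: 27 (2E,4E,6R)-6-hydroxy-6-methylocta-2,4-dienoic acid
Conditions: LiOH, THF/MeOH/H2O, 25 °C; then 1 M HCl, THF, 25 °C
Reagents that add atoms: lithium hydroxide, [Li+].[OH-]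
Why: Saponification followed by mild acid cleaves the ester and the silyl ether; the tertiary carbinol next to an electron-poor diene should not ionise.

**Step 17**
Reactants: 19 (4aR,5R,6S)-6-hydroxy-4a,5-dimethyl-4,4a,5,6-tetrahydronaphthalen-2(3H)-one; 27 (2E,4E,6R)-6-hydroxy-6-methylocta-2,4-dienoic acid
Product: 29 (4aR,5R,6S)-4a,5-dimethyl-2-oxo-2,3,4,4a,5,6-hexahydronaphthalen-6-yl (2E,4E,6R)-6-hydroxy-6-methylocta-2,4-dienoate, via mixed anhydride 28 (not isolated)
Conditions: 27, 2,4,6-trichlorobenzoyl chloride, Et3N, THF, 25 °C; then 19, DMAP, toluene, 25 °C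
Reagents that add atoms: none
Why: Yamaguchi esterification acylates the hindered secondary allylic alcohol with retention at C6, while the tertiary alcohol of the acid is too hindered to compete.

**Step 18**
Reactants: 29 (4aR,5R,6S)-4a,5-dimethyl-2-oxo-2,3,4,4a,5,6-hexahydronaphthalen-6-yl (2E,4E,6R)-6-hydroxy-6-methylocta-2,4-dienoate
Product: 31 (3R,4aR,5R,6S)-3-hydroxy-4a,5-dimethyl-2-oxo-2,3,4,4a,5,6-hexahydronaphthalen-6-yl (2E,4E,6R)-6-hydroxy-6-methylocta-2,4-dienoate, via dipotassium enolate alkoxide 30 (not isolated)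
Conditions: KN(SiMe3)2 (2.3 equiv), THF, −78 °C; then 3-phenyl-2-(phenylsulfonyl)oxaziridine, −78 °C; aq. NH4Cl
Reagents that add atoms: 3-phenyl-2-(phenylsulfonyl)oxaziridine, O=S(=O)(c1ccccc1)N1OC1c1ccccc1
Why: Kinetic deprotonation can occur only at C3 (the dienoate has no alpha-hydrogen and the tertiary alcohol is carried as its alkoxide), and oxygen transfer from the N-sulfonyloxaziridine to the enolate face anti to the axial C4a methyl (enolate hydroxylation) should give the equatorial 3R alcohol, which is also the thermodynamically preferred epimer.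

**Compound list**

1 | 1,4-bis(trimethylsilyl)buta-1,3-diyne | C[Si](C)(C)C#CC#C[Si](C)(C)C | starting material
2 | lithium 4-(trimethylsilyl)buta-1,3-diyn-1-ide | [Li]C#CC#C[Si](C)(C)C | intermediate (not isolated)
3 | 5-(trimethylsilyl)penta-2,4-diynal | O=CC#CC#C[Si](C)(C)C | intermediate
4 | (S)-but-3-yn-2-ol | C#C[C@H](C)O | starting material
5 | (S)-but-3-yn-2-yl methanesulfonate | C#C[C@H](C)OS(C)(=O)=O | intermediate
6 | (aR)-buta-1,2-dien-1-ylzinc methanesulfonate | [H]C([Zn]OS(C)(=O)=O)=[C@@]=C([H])C | intermediate (not isolated)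
7 | (3R,4R)-3-methyl-8-(trimethylsilyl)octa-1,5,7-triyn-4-ol | C#C[C@@H](C)[C@@H](O)C#CC#C[Si](C)(C)C | intermediate
8 | tert-butyl(dimethyl){[(3R,4R)-3-methyl-8-(trimethylsilyl)octa-1,5,7-triyn-4-yl]oxy}silane | C#C[C@@H](C)[C@@H](O[Si](C)(C)C(C)(C)C)C#CC#C[Si](C)(C)C | intermediate
9 | 9-[(1Z,3S,4R)-2-bromo-4-{[tert-butyl(dimethyl)silyl]oxy}-3-methyl-8-(trimethylsilyl)oct-1-en-5,7-diyn-1-yl]-9-borabicyclo[3.3.1]nonane | Br/C(=C\B1C2CCCC1CCC2)[C@@H](C)[C@@H](O[Si](C)(C)C(C)(C)C)C#CC#C[Si](C)(C)C | intermediate (not isolated)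
10 | {[(3S,4R)-2-bromo-3-methyl-8-(trimethylsilyl)oct-1-en-5,7-diyn-4-yl]oxy}(tert-butyl)dimethylsilane | BrC(=C)[C@@H](C)[C@@H](O[Si](C)(C)C(C)(C)C)C#CC#C[Si](C)(C)C | intermediate
11 | 1-ethoxycyclopropan-1-ol | CCOC1(O)CC1 | starting material
12 | [(3R,4R)-4-{[tert-butyl(dimethyl)silyl]oxy}-3-methyl-8-(trimethylsilyl)oct-1-en-5,7-diyn-2-yl]lithium | [Li]C(=C)[C@@H](C)[C@@H](O[Si](C)(C)C(C)(C)C)C#CC#C[Si](C)(C)C | intermediate (not isolated)
13 | bromomagnesium 1-ethoxycyclopropan-1-olate | CCOC1(O[Mg]Br)CC1 | intermediate (not isolated)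
14 | 1-[(3R,4R)-4-{[tert-butyl(dimethyl)silyl]oxy}-3-methyl-8-(trimethylsilyl)oct-1-en-5,7-diyn-2-yl]cyclopropan-1-ol | OC1(CC1)C(=C)[C@@H](C)[C@@H](O[Si](C)(C)C(C)(C)C)C#CC#C[Si](C)(C)C | intermediate
15 | (2R)-2-[(2R,3R)-3-{[tert-butyl(dimethyl)silyl]oxy}-7-(trimethylsilyl)hepta-4,6-diyn-2-yl]-2-methylcyclobutan-1-one | O=C1CC[C@]1(C)[C@@H](C)[C@@H](O[Si](C)(C)C(C)(C)C)C#CC#C[Si](C)(C)C | intermediate
16 | (2R)-2-[(2R,3S,4Z)-3-{[tert-butyl(dimethyl)silyl]oxy}-7-(trimethylsilyl)hept-4-en-6-yn-2-yl]-2-methylcyclobutan-1-one | O=C1CC[C@]1(C)[C@@H](C)[C@@H](O[Si](C)(C)C(C)(C)C)/C=C\C#C[Si](C)(C)C | intermediate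
17 | (2R)-2-[(2R,3S,4Z)-3-{[tert-butyl(dimethyl)silyl]oxy}hept-4-en-6-yn-2-yl]-2-methylcyclobutan-1-one | O=C1CC[C@]1(C)[C@@H](C)[C@@H](O[Si](C)(C)C(C)(C)C)/C=C\C#C | intermediate
18 | (4aR,5R,6S)-6-{[tert-butyl(dimethyl)silyl]oxy}-4a,5-dimethyl-4,4a,5,6-tetrahydronaphthalen-2(3H)-one | CC(C)(C)[Si](C)(C)O[C@H]1C=CC2=CC(=O)CC[C@]2(C)[C@H]1C | intermediate
19 | (4aR,5R,6S)-6-hydroxy-4a,5-dimethyl-4,4a,5,6-tetrahydronaphthalen-2(3H)-one | O[C@H]1C=CC2=CC(=O)CC[C@]2(C)[C@H]1C | intermediate
20 | (R)-2-hydroxy-2-methylbutanoic acid | CC[C@@](C)(O)C(=O)O | starting material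
21 | methyl (R)-2-hydroxy-2-methylbutanoate | CC[C@@](C)(O)C(=O)OC | intermediate
22 | methyl (R)-2-methyl-2-[(triethylsilyl)oxy]butanoate | CC[C@@](C)(O[Si](CC)(CC)CC)C(=O)OC | intermediate
23 | (R)-2-methyl-2-[(triethylsilyl)oxy]butanal | CC[C@@](C)(O[Si](CC)(CC)CC)C=O | intermediate
24 | ethyl (2E)-4-(diethoxyphosphoryl)but-2-enoate | CCOC(=O)/C=C/CP(=O)(OCC)OCC | starting material
25 | lithium salt of the C4 carbanion of ethyl (2E)-4-(diethoxyphosphoryl)but-2-enoate | CCOC(=O)/C=C/[CH-]P(=O)(OCC)OCC.[Li+] | intermediate (not isolated)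
26 | ethyl (2E,4E,6R)-6-methyl-6-[(triethylsilyl)oxy]octa-2,4-dienoate | CC[C@@](C)(O[Si](CC)(CC)CC)/C=C/C=C/C(=O)OCC | intermediate
27 | (2E,4E,6R)-6-hydroxy-6-methylocta-2,4-dienoic acid | CC[C@@](C)(O)/C=C/C=C/C(=O)O | intermediate
28 | (2E,4E,6R)-6-hydroxy-6-methylocta-2,4-dienoic 2,4,6-trichlorobenzoic anhydride | CC[C@@](C)(O)/C=C/C=C/C(=O)OC(=O)c1c(Cl)cc(Cl)cc1Cl | intermediate (not isolated)
29 | (4aR,5R,6S)-4a,5-dimethyl-2-oxo-2,3,4,4a,5,6-hexahydronaphthalen-6-yl (2E,4E,6R)-6-hydroxy-6-methylocta-2,4-dienoate | CC[C@@](C)(O)/C=C/C=C/C(=O)O[C@H]1C=CC2=CC(=O)CC[C@]2(C)[C@H]1C | intermediate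
30 | dipotassium C2/C3 enolate and side-chain alkoxide of 29 | CC[C@@](C)([O-])/C=C/C=C/C(=O)O[C@H]1C=CC2=CC([O-])=CC[C@]2(C)[C@H]1C.[K+].[K+] | intermediate (not isolated)
31 | (3R,4aR,5R,6S)-3-hydroxy-4a,5-dimethyl-2-oxo-2,3,4,4a,5,6-hexahydronaphthalen-6-yl (2E,4E,6R)-6-hydroxy-6-methylocta-2,4-dienoate | CC[C@@](C)(O)/C=C/C=C/C(=O)O[C@H]1C=CC2=CC(=O)[C@H](O)C[C@]2(C)[C@H]1C | target

**Totals**

Total step count: 18. Longest linear sequence: 12 steps (steps 1, 3 to 11, 17, 18).

**Steps most likely to fail**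

Step 10 (key step). The free terminal alkyne may oligomerise or form a vinylidene at rhodium, and rhodium may stay at the less hindered C–C bond and lose CO instead of reaching the proximal bond. The fallback sets out from 16 and comes back at 19. The silyl-capped enyne 16 is used as an internal alkyne in the same rhodium-catalysed ring fusion (the alkyne type most established for this reaction), which should give (4aR,5R,6S)-6-{[tert-butyl(dimethyl)silyl]oxy}-4a,5-dimethyl-1-(trimethylsilyl)-4,4a,5,6-tetrahydronaphthalen-2(3H)-one F1. Bu4NF in wet THF then cleaves both the vinylic C–Si bond alpha to the ketone and the silyl ether, returning alcohol 19.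

Step 7. The migrating cyclopropane bond may attack both faces of the tertiary cation, giving poor facial selectivity at the quaternary carbon. The fallback sets out from 7 and comes back at 15; it replaces open-chain induction by a hydroxyl-directed epoxidation and a stereospecific shift.
- Alcohol 7 is silylated (TESCl, imidazole) to triethyl{[(3R,4R)-3-methyl-8-(trimethylsilyl)octa-1,5,7-triyn-4-yl]oxy}silane F2.
- Markovnikov hydration of the terminal alkyne (Ph3PAuNTf2 cat., MeOH/H2O) gives (3S,4R)-3-methyl-4-[(triethylsilyl)oxy]-8-(trimethylsilyl)octa-5,7-diyn-2-one F3.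
- Wittig reaction with cyclopropylidene(triphenyl)phosphorane (from cyclopropyltriphenylphosphonium bromide and KN(SiMe3)2) gives {[(3R,4R)-2-cyclopropylidene-3-methyl-8-(trimethylsilyl)octa-5,7-diyn-4-yl]oxy}triethylsilane F4.
- Buffered HF·pyridine frees (3R,4R)-2-cyclopropylidene-3-methyl-8-(trimethylsilyl)octa-5,7-diyn-4-ol F5.
- VO(acac)2 with t-BuOOH delivers oxygen from the homoallylic hydroxyl to the alkene face on which the carbinol arm lies (allylic hydrogen in the alkene plane), giving (2S,3R)-2-[(2S)-2-methyl-1-oxaspiro[2.2]pentan-2-yl]-7-(trimethylsilyl)hepta-4,6-diyn-3-ol F6. This rearranges in the flask, with inversion at the epoxide carbon, to (2R)-2-[(2R,3R)-3-hydroxy-7-(trimethylsilyl)hepta-4,6-diyn-2-yl]-2-methylcyclobutan-1-one F7.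
- Silylation with TBSOTf and 2,6-lutidine gives 15.

Step 18. The strongly basic enolate conditions may cause competing deprotonation, acyl transfer or over-oxidation, or oxygen may be delivered to the wrong face. The fallback sets out from 29 and comes back at 31. Non-basic alpha′-acetoxylation of the enone with Mn(OAc)3·2H2O in refluxing benzene (oxidation by trivalent manganese through the enol) should give (3R,4aR,5R,6S)-3-acetoxy-4a,5-dimethyl-2-oxo-2,3,4,4a,5,6-hexahydronaphthalen-6-yl (2E,4E,6R)-6-hydroxy-6-methylocta-2,4-dienoate F8. Brief K2CO3/MeOH at 0 °C then removes the activated alpha-keto acetate in preference to the hindered dienoate and equilibrates C3 to the equatorial alcohol, giving 31.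

**Further compounds**

F1 | step 10 | (4aR,5R,6S)-6-{[tert-butyl(dimethyl)silyl]oxy}-4a,5-dimethyl-1-(trimethylsilyl)-4,4a,5,6-tetrahydronaphthalen-2(3H)-one | CC(C)(C)[Si](C)(C)O[C@H]1C=CC2=C([Si](C)(C)C)C(=O)CC[C@]2(C)[C@H]1C
F2 | step 7 | triethyl{[(3R,4R)-3-methyl-8-(trimethylsilyl)octa-1,5,7-triyn-4-yl]oxy}silane | C#C[C@@H](C)[C@@H](O[Si](CC)(CC)CC)C#CC#C[Si](C)(C)C
F3 | step 7 | (3S,4R)-3-methyl-4-[(triethylsilyl)oxy]-8-(trimethylsilyl)octa-5,7-diyn-2-one | CC(=O)[C@@H](C)[C@@H](O[Si](CC)(CC)CC)C#CC#C[Si](C)(C)C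
F4 | step 7 | {[(3R,4R)-2-cyclopropylidene-3-methyl-8-(trimethylsilyl)octa-5,7-diyn-4-yl]oxy}triethylsilane | CC(=C1CC1)[C@@H](C)[C@@H](O[Si](CC)(CC)CC)C#CC#C[Si](C)(C)C
F5 | step 7 | (3R,4R)-2-cyclopropylidene-3-methyl-8-(trimethylsilyl)octa-5,7-diyn-4-ol | CC(=C1CC1)[C@@H](C)[C@@H](O)C#CC#C[Si](C)(C)C
F6 | step 7 | (2S,3R)-2-[(2S)-2-methyl-1-oxaspiro[2.2]pentan-2-yl]-7-(trimethylsilyl)hepta-4,6-diyn-3-ol | C[C@]1(OC12CC2)[C@@H](C)[C@@H](O)C#CC#C[Si](C)(C)C
F7 | step 7 | (2R)-2-[(2R,3R)-3-hydroxy-7-(trimethylsilyl)hepta-4,6-diyn-2-yl]-2-methylcyclobutan-1-one | O=C1CC[C@]1(C)[C@@H](C)[C@@H](O)C#CC#C[Si](C)(C)C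
F8 | step 18 | (3R,4aR,5R,6S)-3-acetoxy-4a,5-dimethyl-2-oxo-2,3,4,4a,5,6-hexahydronaphthalen-6-yl (2E,4E,6R)-6-hydroxy-6-methylocta-2,4-dienoate | CC[C@@](C)(O)/C=C/C=C/C(=O)O[C@H]1C=CC2=CC(=O)[C@H](OC(C)=O)C[C@]2(C)[C@H]1C
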